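## The problem

The target 15 is a 2,4-dihydroxybenzoic acid whose C6 carries an unbranched fifteen-carbon chain (C1' on the ring to C15'). The skeleton therefore poses two tasks: a tetrasubstituted arene with the chain ortho to the carboxyl group, and a Z double bond at C8'–C9'. The only stereocenter, C10' (R), carries the acetate and is allylic to that double bond. It lies ten carbons from the ring, so nothing in the molecule can direct its formation; control must come from a reagent, a catalyst or an enzyme. Three groups forbid rough treatment. The free β-resorcylic acid loses carbon dioxide on heating or in strong acid. The Z-allylic acetate ionizes under Lewis or Brønsted acids and with zerovalent palladium, with loss of configuration, 1,3-shift or Z-to-E isomerization. The isolated Z alkene excludes hydrogenolysis. Of the three hydroxyl groups only the one on C10' is acylated, so a chemoselective acetylation or deacetylation cannot be avoided. The enabling feature is that C10' is an allylic methylene of what is otherwise a fatty acid. Counted from the carboxyl carbon through arene C1 and C6 into the chain, the molecule is an eighteen-carbon acid with C10' as its thirteenth carbon, in the region that long-chain fatty acid hydroxylases of the CYP102A1 family oxidize. The deoxy acid 11 is, moreover, what a polyketide-type ring synthesis delivers from natural (9Z)-hexadec-9-enoic acid 4, whose double bond already has the right place and geometry.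

## Retrosynthesis

**Acetate last (15 to 12).** The first cut is the ester C–O bond between the acetyl group and O10', leading back through the triacetate 14 to the hydroxy acid 12. An alkyl acetate would not survive the lithium amide bases that assemble the ring precursor, and an oxidizing enzyme cannot install it, so it must follow both. The cut removes only two carbons; its purpose is to expose the C10' hydroxyl for the next disconnection. The forward reaction must place one acetyl group on the secondary alcohol in the presence of two phenols and a carboxyl group. Since the alkyl ester is the least labile of the possible esters, exhaustive acetylation (through the mixed anhydride 13 to 14) and mild cleavage of the aryl acetates is asked to do this without breaking a bond at C10'.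

**The key cut (12 to 11).** The C10'–O bond is replaced by C–H, giving the acid 11, which has no stereocenter. The neighbouring options were C–C cuts beside C10' (carbonyl addition of an alkynyl metal, or a cross-coupling at C7'–C8'). Each requires the chain to be assembled from pieces, with its own asymmetric step, a Z-selective alkene synthesis and oxygen protecting groups. The C–H cut removes the only stereocenter and the only chain heteroatom at once, and leaves a side chain identical to that of a natural fatty acid. The demand on the forward reaction is severe: one oxygen atom into one of two allylic methylenes (C10', not C7'), on one face, without epoxidation of C8'–C9' and without allylic shift. No small reagent offers this. An iron-oxo enzyme that holds the substrate by its carboxylate can in principle, and 11 is shaped like its natural substrates.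

**Ester and ring (11 to 6 and 7).** Acid 11 is reached from its 2-(trimethylsilyl)ethyl ester 10. The arene C1–C6 bond of 10 is cut by a retro-aldol condensation to the triketo ester 9, and the ester C–O bond of 9 is cut to the acylketene 8 and 2-(trimethylsilyl)ethanol 7. Ketene 8 is stored as the diketo-dioxinone 6. Attaching the chain to a preformed resorcylate would need protected phenols and a long functionalized Z-alkenyl partner. The aldol aromatization needs neither: it produces the free phenols directly and takes the chain from a carboxylic acid. The forward reaction must trap the ketene intermolecularly, close C2 onto the C7 ketone only, and give an ester that comes off without hydrogenation or strong acid; fluoride meets the last point.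

**Chain attachment (6 to 3 and 5).** Compound 6 is cut between side-chain C3 and C4, a Claisen-type disconnection to the keto-dioxinone 3 and the acyl imidazole 5. This uses the fatty acid at its natural oxidation level. The forward reaction requires C-acylation at the terminal carbon of the dianion of 3, without O-acylation or double addition.

**Starting materials.** Imidazolide 5 is the activated form of acid 4, and 3 arises from dioxinone 1 and acetyl chloride 2 by acylation of the dienolate. Compounds 1, 2, 4 and 7 are commercial. Acid 4 supplies all fifteen chain carbons and arene C6; its C9–C10 double bond becomes C8'–C9' with Z geometry.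

## Roads not taken

**Alternative 1:** The arene is cut at C5–C6 and C1–C2, a Diels–Alder benzannulation of 1-methoxy-1,3-bis(trimethylsilyloxy)buta-1,3-diene A1 with 2-(trimethylsilyl)ethyl (11Z,13R)-13-acetoxyoctadec-11-en-2-ynoate A2.
- Key step: heating in toluene would join the CH2 terminus of A1 to the chain-bearing alkyne carbon and the ketene acetal carbon to the ester-bearing carbon. Loss of methanol and of the silyl groups on acidic work-up would give 2-(trimethylsilyl)ethyl 6-[(8Z,10R)-10-acetoxypentadec-8-enyl]-2,4-dihydroxybenzoate A3, one fluoride step from 15.
- Merits: the regiochemistry follows from matched polarization, and the phenols appear free. The acetate and the C10' configuration are in place before the ring is made, so no chemoselective acetylation is needed. In that respect this road is better than the chosen one.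
- Weak points: an ynoate with one ester and a β-alkyl group is a sluggish dienophile. The diene is prone to silyl transfer and hydrolysis during prolonged heating, which the Z-allylic acetate must also endure. A2 needs its own asymmetric step, a Z-selective semireduction before the second triple bond is introduced, and a carboxylation, roughly eight steps before the key step. The final fluoride step must spare the acetate.
- Comparison: every step is known chemistry, which the chosen plan cannot claim. The chosen plan sets against this eight steps in all (against about ten), no chiral reagent, a well-behaved ring synthesis, and a single risky step that can be tested on a substrate five steps from bulk chemicals.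

**Alternative 2:** The chain is cut at C7'–C8'.
- Key step: 2-(trimethylsilyl)ethyl 6-(hept-6-enyl)-2,4-bis(methoxymethoxy)benzoate A4, hydroborated at its terminal carbon with 9-borabicyclo[3.3.1]nonane, would be coupled with tert-butyl{[(1Z,3R)-1-iodooct-1-en-3-yl]oxy}dimethylsilane A5. PdCl2(dppf) (dppf = 1,1'-bis(diphenylphosphino)ferrocene) and aqueous Cs2CO3 would give 2-(trimethylsilyl)ethyl 6-[(8Z,10R)-10-(tert-butyldimethylsilyloxy)pentadec-8-enyl]-2,4-bis(methoxymethoxy)benzoate A6 (B-alkyl Suzuki–Miyaura coupling).
- Merits: this is the most dependable sp3–sp2 coupling available. The iodoalkene geometry is transferred with retention, the stereocenter can come from an enantiopure propargylic alcohol, and the route is convergent.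
- Weak points: four protecting groups of three kinds are carried. After the coupling, A6 still needs desilylation at O10', acetylation, removal of two methoxymethyl ethers and removal of the ester. The methoxymethyl ethers come off with acid, which the Z-allylic acetate and the β-resorcylic acid tolerate worst. A4 needs several steps from a protected resorcylate, so the total is about thirteen steps.
- Comparison: this is the most certain of the four roads, since the configuration is bought and not created. The chosen plan answers with roughly half the steps, free phenols throughout and no acid-labile group to remove beside the allylic acetate. It pays with an enzyme that has yet to be found.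

**Alternative 3:** The arene is cut at C1–C6 as in the chosen route, but with the C10' oxygen already in the chain.
- Key step: 6-[(12Z,14R)-14-(tert-butyldimethylsilyloxy)-2,4-dioxononadec-12-enyl]-2,2-dimethyl-4H-1,3-dioxin-4-one A7 would be heated with 7. The trapped trioxo ester would be closed with Cs2CO3 and dilute acid to 2-(trimethylsilyl)ethyl 6-[(8Z,10R)-10-(tert-butyldimethylsilyloxy)pentadec-8-enyl]-2,4-dihydroxybenzoate A8.
- Merits: the ring synthesis is the same reliable one, no step lies beyond known chemistry, and the stereocenter comes from established sources.
- Weak points: the chiral sixteen-carbon acid behind A7 has to be made in about four steps, where the chosen plan buys a natural fatty acid. The allylic silyl ether must pass strong base, 110 °C and an acidic dehydration. After fluoride deprotection the route arrives at 12 and faces the same acetylation problem, so nothing is saved at the end.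
- Comparison: three to four steps longer and dependent on a stoichiometric chiral building block, but safer. Because it converges on 12, its logic is kept, with a more acid-stable silyl group, as the fallback for the enzymatic step.

Key step: step 6

Remark on the chemistry: chain atoms are numbered C1' (on arene C6) to C15', and the enzyme variant of step 6 is assumed to have been found by screening and directed evolution on 11 before the route is run.

## Route

Step 1
Reactants: 1 2,2,6-trimethyl-4H-1,3-dioxin-4-one; 2 acetyl chloride
Product: 3 2,2-dimethyl-6-(2-oxopropyl)-4H-1,3-dioxin-4-one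
Conditions: LiN(SiMe3)2 and 1 (2 equiv each), THF, −78 °C; 2 (1 equiv), −78 °C; 1 M HCl
Reagents that add atoms: none
Why: γ-Deprotonation gives the lithium dienolate of the dioxinone, which is C-acylated at the former 6-methyl carbon by the acid chloride (crossed Claisen-type acylation); the second equivalent of dienolate takes the proton of the more acidic β-keto product and so prevents double acylation.

Step 2
Reactants: 4 (9Z)-hexadec-9-enoic acid (palmitoleic acid)
Product: 5 1-[(9Z)-hexadec-9-enoyl]-1H-imidazole
Conditions: 1,1'-carbonyldiimidazole (1.1 equiv), CH2Cl2, rt; quick water wash, dry, concentrate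
Reagents that add atoms: 1,1'-carbonyldiimidazole, O=C(n1ccnc1)n1ccnc1
Why: Carboxyl activation as the imidazolide with loss of CO2 and imidazole; the neutral conditions leave the Z alkene untouched, and the wash removes imidazole that would otherwise consume base in step 3.

Step 3
Reactants: 3 2,2-dimethyl-6-(2-oxopropyl)-4H-1,3-dioxin-4-one; 5 1-[(9Z)-hexadec-9-enoyl]-1H-imidazole
Product: 6 6-[(12Z)-2,4-dioxononadec-12-enyl]-2,2-dimethyl-4H-1,3-dioxin-4-one
Conditions: 3 (2 equiv), LiN(iPr)2 (4 equiv), THF, −78 °C; 5 (1 equiv), −78 to −20 °C; cold 1 M HCl
Reagents that add atoms: none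
Why: Double deprotonation gives the dianion of the β-keto-dioxinone, whose terminal carbanion is the most nucleophilic site and is C-acylated by the imidazolide (Claisen condensation of a 1,3-dicarbonyl dianion); the diketone product is deprotonated in the flask, which shields it from a second addition.

Step 4
Reactants: 6 6-[(12Z)-2,4-dioxononadec-12-enyl]-2,2-dimethyl-4H-1,3-dioxin-4-one; 7 2-(trimethylsilyl)ethanol
Product: 10 2-(trimethylsilyl)ethyl 2,4-dihydroxy-6-[(8Z)-pentadec-8-enyl]benzoate, via acylketene 8 (not isolated), via triketo ester 9 (not isolated)
Conditions: 7 (2 equiv), PhMe, 110 °C; then Cs2CO3, MeOH, rt; then HCl in MeOH, rt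
Reagents that add atoms: none
Why: Retro-[4+2] fragmentation of the dioxinone releases acetone and acylketene 8, which the alcohol traps as the 3,5,7-trioxo ester 9; Cs2CO3 brings about the intramolecular aldol addition of C2 to the C7 ketone and acid completes dehydration to the arene (biomimetic polyketide cyclization–aromatization), conditions that do not move the isolated Z alkene.

Step 5
Reactants: 10 2-(trimethylsilyl)ethyl 2,4-dihydroxy-6-[(8Z)-pentadec-8-enyl]benzoate
Product: 11 2,4-dihydroxy-6-[(8Z)-pentadec-8-enyl]benzoic acid
Conditions: Bu4NF (4 equiv), THF, 0 °C to rt; cold 1 M HCl to pH 3, no heating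
Reagents that add atoms: none
Why: Fluoride attacks silicon and the 2-silylethyl ester fragments to carboxylate, ethylene and Me3SiF (fluoride-induced β-elimination), so no nucleophile has to reach the hindered, hydrogen-bonded carbonyl; the extra equivalents allow for the two phenols, and the cold work-up guards against decarboxylation.

Step 6
Reactants: 11 2,4-dihydroxy-6-[(8Z)-pentadec-8-enyl]benzoic acid
Product: 12 2,4-dihydroxy-6-[(8Z,10R)-10-hydroxypentadec-8-enyl]benzoic acid
Conditions: engineered CYP102A1 (P450 BM3) variant (cell-free extract), NADP+ (cat.), glucose dehydrogenase, D-glucose, catalase, air, K2HPO4/KH2PO4 buffer (0.1 M, pH 8.0), DMSO (2% v/v), 25 °C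
Reagents that add atoms: dioxygen, O=O
Why: Proposed new method: the oxoiron porphyrin radical cation of the heme (formally tetravalent iron), formed from O2 and two electrons from NADPH, abstracts a hydrogen atom from C10', and the iron-bound hydroxyl recombines with the allylic radical on the same face before it can relocate (oxygen rebound), so the C10'–O bond forms with retention and C8'–C9' stays Z. The closest known reaction type is the subterminal and allylic hydroxylation of long-chain fatty acids by CYP102A1 and its engineered variants; hydroxylation of an alkylresorcylic acid at this site is not known, so the variant has to be found by directed evolution. No ring is closed. The new stereocenter C10' is controlled by the enzyme alone: the active site presents the pro-R hydrogen to the oxidant, and retention turns this into the (R) alcohol. Three selectivities are needed: site (C10' against C7' and the C12' to C14' methylenes), chemo (hydroxylation against epoxidation of C8'–C9') and face. The substrate contributes the carboxylate on arene C1, which can bind at the channel entrance as that of a fatty acid does and fixes the register of the chain with C10' as thirteenth carbon, and the weak allylic C–H bonds, which favour C10' and C7' over saturated positions. The choice between C10' and C7' and the choice of face rest on the evolved pocket.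

Step 7
Reactants: 12 2,4-dihydroxy-6-[(8Z,10R)-10-hydroxypentadec-8-enyl]benzoic acid
Product: 14 2,4-diacetoxy-6-[(8Z,10R)-10-acetoxypentadec-8-enyl]benzoic acid, via mixed anhydride 13 (not isolated)
Conditions: Ac2O (6 equiv), pyridine, DMAP (cat.), CH2Cl2, 0 °C to rt; then H2O, THF, rt; cold dilute HCl wash
Reagents that add atoms: acetic anhydride, CC(=O)OC(C)=O
Why: Nucleophile-catalysed O-acylation esterifies all three hydroxyls without touching the C10'–O bond, so the (R) configuration and Z geometry are kept; the carboxyl group is converted to the acetic mixed anhydride 13, which water opens at the unhindered acetyl carbonyl during work-up. Complete acetylation of the hydrogen-bonded C2 phenol is not essential, because both aryl esters are removed in step 8.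

Step 8
Reactants: 14 2,4-diacetoxy-6-[(8Z,10R)-10-acetoxypentadec-8-enyl]benzoic acid
Product: 15 6-[(8Z,10R)-10-acetoxypentadec-8-enyl]-2,4-dihydroxybenzoic acid
Conditions: NaHCO3 (3 equiv), MeOH–H2O (9:1), rt; cold 1 M HCl to pH 3
Reagents that add atoms: none
Why: Aryl acetates are activated esters (phenoxide leaving group, the C2 acetate further assisted by the neighbouring carboxylate as in acetylsalicylic acid), so bicarbonate-buffered methanolysis (chemoselective transesterification) removes them at room temperature, whereas the secondary alkyl acetate at C10' needs alkoxide-strength base and remains; no bond at C10' is broken.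

## Compound list

1 | 2,2,6-trimethyl-4H-1,3-dioxin-4-one | CC1=CC(=O)OC(C)(C)O1 | starting material
2 | acetyl chloride | CC(Cl)=O | starting material
3 | 2,2-dimethyl-6-(2-oxopropyl)-4H-1,3-dioxin-4-one | CC(=O)CC1=CC(=O)OC(C)(C)O1 | intermediate
4 | (9Z)-hexadec-9-enoic acid (palmitoleic acid) | CCCCCC/C=C\CCCCCCCC(=O)O | starting material
5 | 1-[(9Z)-hexadec-9-enoyl]-1H-imidazole | CCCCCC/C=C\CCCCCCCC(=O)n1ccnc1 | intermediate
6 | 6-[(12Z)-2,4-dioxononadec-12-enyl]-2,2-dimethyl-4H-1,3-dioxin-4-one | CCCCCC/C=C\CCCCCCCC(=O)CC(=O)CC1=CC(=O)OC(C)(C)O1 | intermediate
7 | 2-(trimethylsilyl)ethanol | C[Si](C)(C)CCO | starting material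
8 | (15Z)-3,5,7-trioxodocosa-1,15-dien-1-one (acylketene) | CCCCCC/C=C\CCCCCCCC(=O)CC(=O)CC(=O)C=C=O | intermediate (not isolated)
9 | 2-(trimethylsilyl)ethyl (15Z)-3,5,7-trioxodocos-15-enoate | CCCCCC/C=C\CCCCCCCC(=O)CC(=O)CC(=O)CC(=O)OCC[Si](C)(C)C | intermediate (not isolated)
10 | 2-(trimethylsilyl)ethyl 2,4-dihydroxy-6-[(8Z)-pentadec-8-enyl]benzoate | CCCCCC/C=C\CCCCCCCc1cc(O)cc(O)c1C(=O)OCC[Si](C)(C)C | intermediate
11 | 2,4-dihydroxy-6-[(8Z)-pentadec-8-enyl]benzoic acid | CCCCCC/C=C\CCCCCCCc1cc(O)cc(O)c1C(=O)O | intermediate
12 | 2,4-dihydroxy-6-[(8Z,10R)-10-hydroxypentadec-8-enyl]benzoic acid | CCCCC[C@H](/C=C\CCCCCCCc1cc(O)cc(O)c1C(=O)O)O | intermediate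
13 | acetic 2,4-diacetoxy-6-[(8Z,10R)-10-acetoxypentadec-8-enyl]benzoic anhydride | CCCCC[C@H](/C=C\CCCCCCCc1cc(OC(C)=O)cc(OC(C)=O)c1C(=O)OC(C)=O)OC(C)=O | intermediate (not isolated)
14 | 2,4-diacetoxy-6-[(8Z,10R)-10-acetoxypentadec-8-enyl]benzoic acid | CCCCC[C@H](/C=C\CCCCCCCc1cc(OC(C)=O)cc(OC(C)=O)c1C(=O)O)OC(C)=O | intermediate
15 | 6-[(8Z,10R)-10-acetoxypentadec-8-enyl]-2,4-dihydroxybenzoic acid | CCCCC[C@H](/C=C\CCCCCCCc1cc(O)cc(O)c1C(=O)O)OC(C)=O | target

## Step count and risks

Total: 8 steps. Longest linear sequence: 7 steps (1 or 4 to 15).

**Step 6 (key step).**
- What may go wrong: oxidation at the wrong methylene (C7', or C12' to C14' near the chain end), epoxidation of C8'–C9', and rebound at C8' with allylic shift. Low enantioselectivity, over-oxidation of the new alcohol to the enone, and poor turnover are also possible if the aromatic head does not seat like a fatty acid carboxylate. The substrate biases only toward the two allylic positions, so everything else depends on a variant that may not be found.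
- Fallback: known chemistry, with the oxygen brought in with the chain. It sets out from 3 and returns at 12.
  - Commercial (R)-oct-1-yn-3-ol is silylated (tert-butyldiphenylsilyl chloride, imidazole, DMF) to tert-butyl[(3R)-oct-1-yn-3-yloxy]diphenylsilane F1.
  - Its lithium acetylide (n-BuLi, THF/DMPU) is alkylated with lithium 8-bromooctanoate to (11R)-11-(tert-butyldiphenylsilyloxy)hexadec-9-ynoic acid F2.
  - Semi-hydrogenation (H2, Pd on CaCO3 poisoned with Pb(OAc)2, quinoline) gives (9Z,11R)-11-(tert-butyldiphenylsilyloxy)hexadec-9-enoic acid F3.
  - 1,1'-Carbonyldiimidazole converts it into 1-[(9Z,11R)-11-(tert-butyldiphenylsilyloxy)hexadec-9-enoyl]-1H-imidazole F4.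
  - F4 acylates the dianion of 3 as in step 3 to give 6-[(12Z,14R)-14-(tert-butyldiphenylsilyloxy)-2,4-dioxononadec-12-enyl]-2,2-dimethyl-4H-1,3-dioxin-4-one F5.
  - Thermolysis with 7 and aromatization as in step 4, acidifying with acetic acid, give 2-(trimethylsilyl)ethyl 6-[(8Z,10R)-10-(tert-butyldiphenylsilyloxy)pentadec-8-enyl]-2,4-dihydroxybenzoate F6.
  - Excess Bu4NF in THF removes the silyl ether and the silylethyl ester together and gives 12.

**Step 3.**
- What may go wrong: the dianion is quenched by proton transfer from the more acidic product or from residual imidazole, and O-acylation or acylation at the internal carbon may compete. The terminal carbanion is only kinetically preferred.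
- Fallback: soft enolization in place of the dianion. It sets out from 4 and 1 and returns at 6.
  - Acid 4 is converted with oxalyl chloride and catalytic DMF into (9Z)-hexadec-9-enoyl chloride F7.
  - The lithium dienolate of 1 is acylated with allyl 3-chloro-3-oxopropanoate to allyl 4-(2,2-dimethyl-4-oxo-4H-1,3-dioxin-6-yl)-3-oxobutanoate F8.
  - MgCl2 and pyridine in CH2Cl2 enolize F8 as its magnesium chelate, which is C-acylated by F7 to allyl (11Z)-2-[(2,2-dimethyl-4-oxo-4H-1,3-dioxin-6-yl)acetyl]-3-oxooctadec-11-enoate F9.
  - Pd(PPh3)4 and morpholine in THF remove the allyl group, and the β-keto acid loses CO2 to give 6.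

**Step 4.**
- What may go wrong: the acylketene may be captured by its own enol oxygen (pyranone formation) faster than by the alcohol. The trioxo ester may also close in another mode or exchange its ester with methanol before the aldol step.
- Fallback: aromatization without generating a ketene. It sets out from 6 and returns at 11, which also bypasses step 5.
  - Et3N in CH2Cl2 at rt effects the aldol condensation with the dioxinone ring intact and gives 7-hydroxy-2,2-dimethyl-5-[(8Z)-pentadec-8-enyl]-4H-1,3-benzodioxin-4-one F10.
  - KOH in aqueous DMSO opens the acetonide lactone, and cold acidification gives 11.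

**Step 8.**
- What may go wrong: incomplete discrimination between the esters, either partial methanolysis of the C10' acetate on extended reaction or slow loss of the C2 acetate. Selectivity rests only on leaving-group ability.
- Fallback: selectivity by enzyme fit in place of basicity. It sets out from 14 and returns at 15. Immobilized Candida antarctica lipase B with n-butanol in tert-butyl methyl ether at 30 °C transfers the aryl acetyl groups to butanol under neutral conditions. The secondary acetate, flanked by two long chains, is a poor substrate for the enzyme. No new compound is made.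

## Further compounds

F1 | step 6 | tert-butyl[(3R)-oct-1-yn-3-yloxy]diphenylsilane | CCCCC[C@H](C#C)O[Si](c1ccccc1)(c1ccccc1)C(C)(C)C
F2 | step 6 | (11R)-11-(tert-butyldiphenylsilyloxy)hexadec-9-ynoic acid | CCCCC[C@H](C#CCCCCCCCC(=O)O)O[Si](c1ccccc1)(c1ccccc1)C(C)(C)C
F3 | step 6 | (9Z,11R)-11-(tert-butyldiphenylsilyloxy)hexadec-9-enoic acid | CCCCC[C@H](/C=C\CCCCCCCC(=O)O)O[Si](c1ccccc1)(c1ccccc1)C(C)(C)C
F4 | step 6 | 1-[(9Z,11R)-11-(tert-butyldiphenylsilyloxy)hexadec-9-enoyl]-1H-imidazole | CCCCC[C@H](/C=C\CCCCCCCC(=O)n1ccnc1)O[Si](c1ccccc1)(c1ccccc1)C(C)(C)C
F5 | step 6 | 6-[(12Z,14R)-14-(tert-butyldiphenylsilyloxy)-2,4-dioxononadec-12-enyl]-2,2-dimethyl-4H-1,3-dioxin-4-one | CCCCC[C@H](/C=C\CCCCCCCC(=O)CC(=O)CC1=CC(=O)OC(C)(C)O1)O[Si](c1ccccc1)(c1ccccc1)C(C)(C)C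
F6 | step 6 | 2-(trimethylsilyl)ethyl 6-[(8Z,10R)-10-(tert-butyldiphenylsilyloxy)pentadec-8-enyl]-2,4-dihydroxybenzoate | CCCCC[C@H](/C=C\CCCCCCCc1cc(O)cc(O)c1C(=O)OCC[Si](C)(C)C)O[Si](c1ccccc1)(c1ccccc1)C(C)(C)C
F7 | step 3 | (9Z)-hexadec-9-enoyl chloride | CCCCCC/C=C\CCCCCCCC(Cl)=O
F8 | step 3 | allyl 4-(2,2-dimethyl-4-oxo-4H-1,3-dioxin-6-yl)-3-oxobutanoate | C=CCOC(=O)CC(=O)CC1=CC(=O)OC(C)(C)O1
F9 | step 3 | allyl (11Z)-2-[(2,2-dimethyl-4-oxo-4H-1,3-dioxin-6-yl)acetyl]-3-oxooctadec-11-enoate | C=CCOC(=O)C(C(=O)CCCCCCC/C=C\CCCCCC)C(=O)CC1=CC(=O)OC(C)(C)O1
F10 | step 4 | 7-hydroxy-2,2-dimethyl-5-[(8Z)-pentadec-8-enyl]-4H-1,3-benzodioxin-4-one | CCCCCC/C=C\CCCCCCCc1cc(O)cc2c1C(=O)OC(C)(C)O2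
F0 | step 8 | none | none
A1 | alternative 1 | 1-methoxy-1,3-bis(trimethylsilyloxy)buta-1,3-diene | COC(=CC(=C)O[Si](C)(C)C)O[Si](C)(C)C
A2 | alternative 1 | 2-(trimethylsilyl)ethyl (11Z,13R)-13-acetoxyoctadec-11-en-2-ynoate | CCCCC[C@H](/C=C\CCCCCCCC#CC(=O)OCC[Si](C)(C)C)OC(C)=O
A3 | alternative 1 | 2-(trimethylsilyl)ethyl 6-[(8Z,10R)-10-acetoxypentadec-8-enyl]-2,4-dihydroxybenzoate | CCCCC[C@H](/C=C\CCCCCCCc1cc(O)cc(O)c1C(=O)OCC[Si](C)(C)C)OC(C)=O
A4 | alternative 2 | 2-(trimethylsilyl)ethyl 6-(hept-6-enyl)-2,4-bis(methoxymethoxy)benzoate | C=CCCCCCc1cc(OCOC)cc(OCOC)c1C(=O)OCC[Si](C)(C)C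
A5 | alternative 2 | tert-butyl{[(1Z,3R)-1-iodooct-1-en-3-yl]oxy}dimethylsilane | CCCCC[C@H](/C=C\I)O[Si](C)(C)C(C)(C)C
A6 | alternative 2 | 2-(trimethylsilyl)ethyl 6-[(8Z,10R)-10-(tert-butyldimethylsilyloxy)pentadec-8-enyl]-2,4-bis(methoxymethoxy)benzoate | CCCCC[C@H](/C=C\CCCCCCCc1cc(OCOC)cc(OCOC)c1C(=O)OCC[Si](C)(C)C)O[Si](C)(C)C(C)(C)C
A7 | alternative 3 | 6-[(12Z,14R)-14-(tert-butyldimethylsilyloxy)-2,4-dioxononadec-12-enyl]-2,2-dimethyl-4H-1,3-dioxin-4-one | CCCCC[C@H](/C=C\CCCCCCCC(=O)CC(=O)CC1=CC(=O)OC(C)(C)O1)O[Si](C)(C)C(C)(C)C
A8 | alternative 3 | 2-(trimethylsilyl)ethyl 6-[(8Z,10R)-10-(tert-butyldimethylsilyloxy)pentadec-8-enyl]-2,4-dihydroxybenzoate | CCCCC[C@H](/C=C\CCCCCCCc1cc(O)cc(O)c1C(=O)OCC[Si](C)(C)C)O[Si](C)(C)C(C)(C)C
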